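**Plan**

1. Retrosynthesis: the C2 silyl ether and the two ester C–O bonds at C8 and C9 go back to the Z C8=C9 olefin of macrocycle 27. C8=C9 is cut by ring-closing metathesis to diene 26. C9–C10 (Stille) and C1=C10 (Wittig) are cut to aldehyde 20. Then C11=C13, C7–C8, C6–C7, the epoxide, C4–C15, C5–C6 and C3–C4 lead back to (S)-glycidyl PMB ether 1.
2. Forward: the C1–C6 chain is built linearly and epoxidised. The γ-lactone is closed on the new C6 carbinol (butenolide, then vinyl and methylene groups). The 2-vinyl enoate is attached at C1, the ten-membered ring is closed by metathesis, and the C8/C9 oxygens come last.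
3. Stereochemistry: C2 comes from 1. The Z C4=C5 geometry comes from syn-carbocupration, C4/C5 from Sharpless epoxidation, C6 from Felkin–Anh addition to the epoxy aldehyde, C7 from anti cuprate addition. C9 comes from face-selective osmylation (kept through two inversions), C8 from inversion by the neighbouring 9-angelate.
4. Feature used: in the ten-membered carbocycle C1–C10, the two acyloxy carbons C8 and C9 are direct neighbours, flanked by the lactone ring (C6, C7, C11, C12, O) and the C1=C10 enoate. Both C–O bonds can therefore be drawn from one C8=C9 double bond, which is the bond a metathesis between a vinyl group on C7 and one on C10 closes.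

Key step: step 17

Remarks: atoms carry germacranolide numbers (ring C1–C10, lactone C11–C13 closed on O6, ester carbon C14 on C10, methyl C15 on C4); TBS = tert-butyldimethylsilyl, PMB = 4-methoxybenzyl; 1 is taken as a purchasable material. Assumption: OsO4 adds to the Z C8=C9 bond of 27 so that the new C8–O bond is trans to the C7–C11 bond (the exposed face of a cis-cycloalkene with an allylic ring substituent); steps 19–21 are built on that outcome, and the opposite outcome is covered at the end.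

**Route**

Step 1
Reactants: 1 (S)-glycidyl PMB ether; 2 lithium acetylide–ethylenediamine complex
Product: 3 (S)-1-[(4-methoxybenzyl)oxy]pent-4-yn-2-ol
Conditions: DMSO, 0 °C to rt; H2O
Reagents that add atoms: none
Why: SN2 opening of the terminal epoxide by the acetylide at the unsubstituted carbon (C3) leaves the stereocentre of 1 untouched, which becomes C2 (S).

Step 2
Reactants: 3 homopropargylic alcohol
Product: 4 (S)-tert-butyl({1-[(4-methoxybenzyl)oxy]pent-4-yn-2-yl}oxy)dimethylsilane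
Conditions: TBSCl, imidazole, DMF, rt
Reagents that add atoms: tert-butyldimethylsilyl chloride, CC(C)(C)[Si](C)(C)Cl
Why: standard silylation of a secondary alcohol; the TBS ether at O2 is meant to last until the final step.

Step 3
Reactants: 4 silyl ether alkyne
Product: 5 methyl (S)-5-(TBSO)-6-(PMBO)hex-2-ynoate
Conditions: n-BuLi, THF, −78 °C; ClCO2Me, −78 to 0 °C
Reagents that add atoms: methyl chloroformate, COC(=O)Cl
Why: C-acylation of the lithium acetylide with a chloroformate gives the alkynoate and brings in C6.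

Step 4
Reactants: 5 alkynoate
Product: 6 methyl (2Z,5S)-5-(TBSO)-6-(PMBO)-3-methylhex-2-enoate
Conditions: Me2CuLi (MeLi, CuI), THF, −78 °C; aq. NH4Cl at −78 °C
Reagents that add atoms: lithium dimethylcuprate, [Li+].C[Cu-]C
Why: syn-carbocupration of an alkynoate with cold protonation (Corey–Katzenellenbogen) places the new methyl (C15) cis to H5 and so the C3 chain cis to C6, the Z olefin that maps onto the cis-epoxide.

Step 5
Reactants: 6 Z-enoate
Product: 7 (2Z,5S)-5-(TBSO)-6-(PMBO)-3-methylhex-2-en-1-ol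
Conditions: iBu2AlH, CH2Cl2, −78 °C; potassium sodium tartrate (aq.)
Reagents that add atoms: none
Why: 1,2-reduction of the enoate ester by the aluminium hydride gives the allylic alcohol without touching the olefin geometry.

Step 6
Reactants: 7 Z-allylic alcohol
Product: 8 [(2S,3R)-3-{(2S)-2-(TBSO)-3-(PMBO)propyl}-3-methyloxiran-2-yl]methanol
Conditions: Ti(OiPr)4, L-(+)-diethyl tartrate, t-BuOOH, 4 Å MS, CH2Cl2, −20 °C
Reagents that add atoms: tert-butyl hydroperoxide, CC(C)(C)OO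
Why: Sharpless asymmetric epoxidation of a nerol-type allylic alcohol; the L-(+)-tartrate complex delivers oxygen to the face that gives the (2S,3R)-epoxy alcohol, setting C5 (S) and C4 (R) under reagent control.

Step 7
Reactants: 8 epoxy alcohol
Product: 9 (2R,3R)-3-{(2S)-2-(TBSO)-3-(PMBO)propyl}-3-methyloxirane-2-carbaldehyde
Conditions: Dess–Martin periodinane, NaHCO3, CH2Cl2, 0 °C to rt
Reagents that add atoms: none
Why: buffered Dess–Martin oxidation of a 2,3-epoxy alcohol gives the epoxy aldehyde, which should be used without storage.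

Step 8
Reactants: 9 epoxy aldehyde; 10 methyl propiolate
Product: 11 methyl (4S)-4-hydroxy-4-[(2S,3R)-3-{(2S)-2-(TBSO)-3-(PMBO)propyl}-3-methyloxiran-2-yl]but-2-ynoate
Conditions: 10, LiN(SiMe3)2, THF, −78 °C; then 9, −78 °C; AcOH
Reagents that add atoms: none
Why: 1,2-addition of lithium methyl propiolate; Felkin–Anh attack anti to the C5–O bond of the cis-substituted epoxy aldehyde should give the 5,6-anti alcohol, which is C6 (S).

Step 9
Reactants: 11 hydroxy alkynoate
Product: 13 (5S)-5-[(2S,3R)-3-{(2S)-2-(TBSO)-3-(PMBO)propyl}-3-methyloxiran-2-yl]furan-2(5H)-one, via (Z)-hydroxy enoate 12 (not isolated)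
Conditions: H2 (1 atm), Pd/CaCO3–Pb(OAc)2 (Lindlar catalyst), quinoline, EtOAc, rt; then SiO2, CH2Cl2, rt
Reagents that add atoms: none
Why: Lindlar semi-hydrogenation gives the Z-4-hydroxy enoate, which lactonises to the butenolide (classical butenolide synthesis) with C6 untouched.

Step 10
Reactants: 13 butenolide; 14 vinylmagnesium bromide
Product: 15 (4R,5S)-5-[(2S,3R)-3-{(2S)-2-(TBSO)-3-(PMBO)propyl}-3-methyloxiran-2-yl]-4-vinyldihydrofuran-2(3H)-one
Conditions: 14, CuBr·SMe2, THF, −78 to −40 °C; aq. NH4Cl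
Reagents that add atoms: none
Why: conjugate addition of a vinyl cuprate to a γ-substituted butenolide occurs anti to the γ-substituent, which sets C7 trans to C6.

Step 11
Reactants: 15 vinyl lactone
Product: 18 (4S,5S)-3-methylene-5-[(2S,3R)-3-{(2S)-2-(TBSO)-3-(PMBO)propyl}-3-methyloxiran-2-yl]-4-vinyldihydrofuran-2(3H)-one, via Mannich base 16 (not isolated), via ammonium iodide 17 (not isolated)
Conditions: LiN(SiMe3)2, THF, −78 °C; CH2=NMe2+ I−, −78 °C to rt; MeI, MeOH, rt; NaHCO3 (aq.), CH2Cl2, rt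
Reagents that add atoms: N,N-dimethylmethyleneiminium iodide (Eschenmoser's salt), C=[N+](C)C.[I-]
Why: α-methylenation of the lactone by Mannich reaction of its lithium enolate, N-methylation and elimination of trimethylamine; C11 ends sp2, so no stereocentre is at stake.

Step 12
Reactants: 18 methylene lactone PMB ether
Product: 19 (4S,5S)-5-[(2S,3R)-3-{(2S)-2-(TBSO)-3-hydroxypropyl}-3-methyloxiran-2-yl]-3-methylene-4-vinyldihydrofuran-2(3H)-one
Conditions: DDQ, CH2Cl2/pH 7 buffer, 0 °C to rt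
Reagents that add atoms: none
Why: oxidative cleavage of the PMB ether with DDQ spares the silyl ether, the epoxide and the electron-poor or unactivated olefins.

Step 13
Reactants: 19 primary alcohol
Product: 20 (2S)-2-(TBSO)-3-[(2R,3S)-2-methyl-3-{(2S,3S)-4-methylene-5-oxo-3-vinyltetrahydrofuran-2-yl}oxiran-2-yl]propanal
Conditions: Dess–Martin periodinane, NaHCO3, CH2Cl2, 0 °C
Reagents that add atoms: none
Why: Dess–Martin oxidation gives the α-silyloxy aldehyde under neutral conditions that should not epimerise C2.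

Step 14
Reactants: 21 methyl (triphenylphosphoranylidene)acetate
Product: 23 methyl bromo(triphenylphosphoranylidene)acetate, via bromophosphonium bromide 22 (not isolated)
Conditions: Br2, CH2Cl2, 0 °C; then NaOH (aq.), 0 °C
Reagents that add atoms: bromine, BrBr
Why: bromination of the stabilised ylide and deprotonation of the bromophosphonium salt is the established preparation of the α-bromo ylide.

Step 15
Reactants: 20 aldehyde; 23 α-bromo ylide
Product: 24 methyl (2Z,4S)-2-bromo-4-(TBSO)-5-[(2R,3S)-2-methyl-3-{(2S,3S)-4-methylene-5-oxo-3-vinyltetrahydrofuran-2-yl}oxiran-2-yl]pent-2-enoate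
Conditions: CH2Cl2, rt
Reagents that add atoms: none
Why: Wittig olefination with the stabilised α-bromo ylide puts the ester trans to the C2 chain, so bromine (the future site of C9) is cis to C2 on C1=C10.

Step 16
Reactants: 24 bromo enoate; 25 tributyl(vinyl)stannane
Product: 26 methyl (2E,4S)-4-(TBSO)-5-[(2R,3S)-2-methyl-3-{(2S,3S)-4-methylene-5-oxo-3-vinyltetrahydrofuran-2-yl}oxiran-2-yl]-2-vinylpent-2-enoate
Conditions: Pd2(dba)3, AsPh3, CuI, NMP, 40 °C
Reagents that add atoms: none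
Why: Stille coupling of the alkenyl bromide proceeds with retention, so the new vinyl group (C9) stays cis to C2.

Step 17
Reactants: 26 acyclic diene with methylene lactone, cis-epoxide and 2-vinyl enoate
Product: 27 methyl (1(10)E,8Z)-(2S,4R,5S,6S,7S)-2-(TBSO)-4,5-epoxygermacra-1(10),8,11(13)-trien-12,6-olid-14-oate
Conditions: second-generation Grubbs catalyst RuCl2(=CHPh)(PCy3)(H2IMes), 1,4-benzoquinone, toluene (1 mM), 80 °C
Reagents that add atoms: none
Why: The ruthenium alkylidene should load by [2+2] cycloaddition and cycloreversion on the unhindered C7 vinyl group, and the C8 carbene so formed adds to the terminal CH2=CH of the 2-vinyl enoate; collapse of that ruthenacyclobutane makes C8=C9 and expels ethylene. The closest known reaction type is the ring-closing metathesis of 1,ω-dienes to ten-membered Z-cycloalkenes with this catalyst, here in its ene–diene form, which leaves a conjugated diene. The one ring formed, the carbocycle C1–C10, is closed head-to-head between the two vinyl CH carbons, so the new olefin lies inside the ring. No stereocentre is made; C8=C9 is expected to be Z because an E olefin next to the cis C1=C10 bond, the cis-epoxide and the trans-fused lactone would strain a ten-membered ring far more. The step needs site selectivity among four olefins and cyclisation in preference to oligomerisation: the trisubstituted enoate and the 1,1-disubstituted methylene lactone are electron-poor and hindered, and the only other intramolecular partner of the C8 carbene, C13, would give a cyclobutene. High dilution and the three rigid units of 26 (lactone, cis-epoxide, C1=C10 with C2 and C9 cis) should bring the two vinyl groups together.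

Step 18
Reactants: 27 macrocyclic triene
Product: 28 methyl (2S,4R,5S,6S,7R,8R,9S)-2-(TBSO)-4,5-epoxy-8,9-dihydroxygermacra-1(10),11(13)-dien-12,6-olid-14-oate
Conditions: OsO4 (5 mol %), NMO, acetone/H2O, 0 °C
Reagents that add atoms: osmium tetroxide, O=[Os](=O)(=O)=O; N-methylmorpholine N-oxide, C[N+]1([O-])CCOCC1; water, O
Why: Upjohn dihydroxylation (syn [3+2] addition) should take the only olefin not directly conjugated with a carbonyl group and add trans to the C7–C11 bond, giving C9–O as in the target and C8–O epimeric.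

Step 19
Reactants: 28 cis-diol
Product: 30 8,9-cyclic sulfate of 28, via cyclic sulfite 29 (not isolated)
Conditions: SOCl2, Et3N, CH2Cl2, 0 °C; then RuCl3 (cat.), NaIO4, MeCN/H2O, 0 °C
Reagents that add atoms: thionyl chloride, O=S(Cl)Cl; sodium periodate, [Na+].[O-][I](=O)(=O)=O
Why: Sharpless cyclic sulfate synthesis (cyclic sulfite, then RuO4-catalysed oxidation) activates both C–O bonds without change of configuration.

Step 20
Reactants: 30 cyclic sulfate; 31 angelic acid
Product: 33 methyl (2S,4R,5S,6S,7R,8R,9R)-9-angeloyloxy-2-(TBSO)-4,5-epoxy-8-hydroxygermacra-1(10),11(13)-dien-12,6-olid-14-oate, via caesium sulfate monoester 32 (not isolated)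
Conditions: 31, Cs2CO3, DMF, rt; then H2SO4 (cat.), H2O (1 equiv), THF, rt
Reagents that add atoms: none
Why: SN2 opening of the cyclic sulfate by caesium angelate at the allylic carbon C9 (inversion), then acid-catalysed hydrolysis of the C8 sulfate monoester with S–O cleavage (retention at C8).

Step 21
Reactants: 33 trans-hydroxy angelate
Product: 36 methyl (2S,4R,5S,6S,7R,8S,9S)-9-acetoxy-8-angeloyloxy-2-(TBSO)-4,5-epoxygermacra-1(10),11(13)-dien-12,6-olid-14-oate, via triflate 34 (not isolated), via dioxolanylium triflate 35 (not isolated)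
Conditions: Tf2O, 2,6-di-tert-butyl-4-methylpyridine, CH2Cl2, −40 to 0 °C; then Bu4NOAc, toluene, rt to 40 °C
Reagents that add atoms: tetrabutylammonium acetate, CCCC[N+](CCCC)(CCCC)CCCC.CC(=O)[O-]
Why: the 8-triflate is displaced from the rear by the carbonyl oxygen of the trans-vicinal 9-angelate (neighbouring-group participation, inversion at C8), and acetate opens the resulting 1,3-dioxolan-2-ylium ion at allylic C9 with a second inversion (second stage of a Prévost reaction), leaving angeloyl on O8 and acetate on C9 as in the target.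

Step 22
Reactants: 36 silyl ether of the target
Product: 37 methyl (2S,4R,5S,6S,7R,8S,9S)-9-acetoxy-8-angeloyloxy-4,5-epoxy-2-hydroxygermacra-1(10),11(13)-dien-12,6-olid-14-oate (CNP0278274.1)
Conditions: HF·pyridine, pyridine, THF, 0 °C to rt
Reagents that add atoms: none
Why: buffered fluoride cleavage of the secondary TBS ether is mild enough for the two esters, the epoxide and the methylene lactone.

**Compound list**

1 | (S)-2-{[(4-methoxybenzyl)oxy]methyl}oxirane | COc1ccc(COC[C@@H]2CO2)cc1 | starting material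
2 | lithium acetylide–ethylenediamine complex | [Li+].[C-]#C.NCCN | starting material
3 | (S)-1-[(4-methoxybenzyl)oxy]pent-4-yn-2-ol | COc1ccc(COC[C@@H](O)CC#C)cc1 | intermediate
4 | (S)-tert-butyl({1-[(4-methoxybenzyl)oxy]pent-4-yn-2-yl}oxy)dimethylsilane | COc1ccc(COC[C@@H](O[Si](C)(C)C(C)(C)C)CC#C)cc1 | intermediate
5 | methyl (S)-5-(TBSO)-6-(PMBO)hex-2-ynoate | COc1ccc(COC[C@@H](O[Si](C)(C)C(C)(C)C)CC#CC(=O)OC)cc1 | intermediate
6 | methyl (2Z,5S)-5-(TBSO)-6-(PMBO)-3-methylhex-2-enoate | COc1ccc(COC[C@@H](O[Si](C)(C)C(C)(C)C)C/C(C)=C\C(=O)OC)cc1 | intermediate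
7 | (2Z,5S)-5-(TBSO)-6-(PMBO)-3-methylhex-2-en-1-ol | COc1ccc(COC[C@@H](O[Si](C)(C)C(C)(C)C)C/C(C)=C\CO)cc1 | intermediate
8 | [(2S,3R)-3-{(2S)-2-(TBSO)-3-(PMBO)propyl}-3-methyloxiran-2-yl]methanol | COc1ccc(COC[C@@H](O[Si](C)(C)C(C)(C)C)C[C@@]2(C)O[C@H]2CO)cc1 | intermediate
9 | (2R,3R)-3-{(2S)-2-(TBSO)-3-(PMBO)propyl}-3-methyloxirane-2-carbaldehyde | COc1ccc(COC[C@@H](O[Si](C)(C)C(C)(C)C)C[C@@]2(C)O[C@H]2C=O)cc1 | intermediate
10 | methyl propiolate | C#CC(=O)OC | starting material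
11 | methyl (4S)-4-hydroxy-4-[(2S,3R)-3-{(2S)-2-(TBSO)-3-(PMBO)propyl}-3-methyloxiran-2-yl]but-2-ynoate | COc1ccc(COC[C@@H](O[Si](C)(C)C(C)(C)C)C[C@@]2(C)O[C@H]2[C@@H](O)C#CC(=O)OC)cc1 | intermediate
12 | methyl (2Z,4S)-4-hydroxy-4-[(2S,3R)-3-{(2S)-2-(TBSO)-3-(PMBO)propyl}-3-methyloxiran-2-yl]but-2-enoate | COc1ccc(COC[C@@H](O[Si](C)(C)C(C)(C)C)C[C@@]2(C)O[C@H]2[C@@H](O)/C=C\C(=O)OC)cc1 | intermediate (not isolated)
13 | (5S)-5-[(2S,3R)-3-{(2S)-2-(TBSO)-3-(PMBO)propyl}-3-methyloxiran-2-yl]furan-2(5H)-one | COc1ccc(COC[C@@H](O[Si](C)(C)C(C)(C)C)C[C@@]2(C)O[C@H]2[C@H]3OC(=O)C=C3)cc1 | intermediate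
14 | vinylmagnesium bromide | C=C[Mg]Br | starting material
15 | (4R,5S)-5-[(2S,3R)-3-{(2S)-2-(TBSO)-3-(PMBO)propyl}-3-methyloxiran-2-yl]-4-vinyldihydrofuran-2(3H)-one | COc1ccc(COC[C@@H](O[Si](C)(C)C(C)(C)C)C[C@@]2(C)O[C@H]2[C@H]3OC(=O)C[C@@H]3C=C)cc1 | intermediate
16 | (3RS,4S,5S)-3-[(dimethylamino)methyl] derivative of 15 (C3 not defined) | COc1ccc(COC[C@@H](O[Si](C)(C)C(C)(C)C)C[C@@]2(C)O[C@H]2[C@H]3OC(=O)C(CN(C)C)[C@@H]3C=C)cc1 | intermediate (not isolated)
17 | N-methyl ammonium iodide of 16 | COc1ccc(COC[C@@H](O[Si](C)(C)C(C)(C)C)C[C@@]2(C)O[C@H]2[C@H]3OC(=O)C(C[N+](C)(C)C)[C@@H]3C=C)cc1.[I-] | intermediate (not isolated)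
18 | (4S,5S)-3-methylene-5-[(2S,3R)-3-{(2S)-2-(TBSO)-3-(PMBO)propyl}-3-methyloxiran-2-yl]-4-vinyldihydrofuran-2(3H)-one | COc1ccc(COC[C@@H](O[Si](C)(C)C(C)(C)C)C[C@@]2(C)O[C@H]2[C@H]3OC(=O)C(=C)[C@@H]3C=C)cc1 | intermediate
19 | (4S,5S)-5-[(2S,3R)-3-{(2S)-2-(TBSO)-3-hydroxypropyl}-3-methyloxiran-2-yl]-3-methylene-4-vinyldihydrofuran-2(3H)-one | OC[C@@H](O[Si](C)(C)C(C)(C)C)C[C@@]1(C)O[C@H]1[C@H]2OC(=O)C(=C)[C@@H]2C=C | intermediate
20 | (2S)-2-(TBSO)-3-[(2R,3S)-2-methyl-3-{(2S,3S)-4-methylene-5-oxo-3-vinyltetrahydrofuran-2-yl}oxiran-2-yl]propanal | O=C[C@@H](O[Si](C)(C)C(C)(C)C)C[C@@]1(C)O[C@H]1[C@H]2OC(=O)C(=C)[C@@H]2C=C | intermediate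
21 | methyl (triphenylphosphoranylidene)acetate | COC(=O)C=P(c1ccccc1)(c1ccccc1)c1ccccc1 | starting material
22 | [bromo(methoxycarbonyl)methyl]triphenylphosphonium bromide | COC(=O)C(Br)[P+](c1ccccc1)(c1ccccc1)c1ccccc1.[Br-] | intermediate (not isolated)
23 | methyl bromo(triphenylphosphoranylidene)acetate | COC(=O)C(Br)=P(c1ccccc1)(c1ccccc1)c1ccccc1 | intermediate
24 | methyl (2Z,4S)-2-bromo-4-(TBSO)-5-[(2R,3S)-2-methyl-3-{(2S,3S)-4-methylene-5-oxo-3-vinyltetrahydrofuran-2-yl}oxiran-2-yl]pent-2-enoate | C=C[C@H]1C(=C)C(=O)O[C@@H]1[C@@H]1O[C@]1(C)C[C@H](O[Si](C)(C)C(C)(C)C)/C=C(\Br)C(=O)OC | intermediate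
25 | tributyl(vinyl)stannane | CCCC[Sn](CCCC)(CCCC)C=C | starting material
26 | methyl (2E,4S)-4-(TBSO)-5-[(2R,3S)-2-methyl-3-{(2S,3S)-4-methylene-5-oxo-3-vinyltetrahydrofuran-2-yl}oxiran-2-yl]-2-vinylpent-2-enoate (2-vinyl group cis to C4 of the chain) | C=C[C@H]1C(=C)C(=O)O[C@@H]1[C@@H]1O[C@]1(C)C[C@H](O[Si](C)(C)C(C)(C)C)/C=C(\C=C)C(=O)OC | intermediate
27 | methyl (1(10)E,8Z)-(2S,4R,5S,6S,7S)-2-(TBSO)-4,5-epoxygermacra-1(10),8,11(13)-trien-12,6-olid-14-oate | C=C1C(=O)O[C@H]2[C@H]1/C=C\C(C(=O)OC)=C/[C@@H](O[Si](C)(C)C(C)(C)C)C[C@@]1(C)O[C@@H]21 | intermediate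
28 | methyl (2S,4R,5S,6S,7R,8R,9S)-2-(TBSO)-4,5-epoxy-8,9-dihydroxygermacra-1(10),11(13)-dien-12,6-olid-14-oate | C=C1C(=O)O[C@H]2[C@H]1[C@@H](O)[C@@H](O)/C(C(=O)OC)=C\[C@@H](O[Si](C)(C)C(C)(C)C)C[C@@]1(C)O[C@@H]21 | intermediate
29 | 8,9-cyclic sulfite of 28 (sulfur configuration not defined) | C=C1C(=O)O[C@H]2[C@H]1[C@@H](O3)[C@@H](OS3=O)/C(C(=O)OC)=C\[C@@H](O[Si](C)(C)C(C)(C)C)C[C@@]1(C)O[C@@H]21 | intermediate (not isolated)
30 | 8,9-cyclic sulfate of 28 | C=C1C(=O)O[C@H]2[C@H]1[C@@H](O3)[C@@H](OS3(=O)=O)/C(C(=O)OC)=C\[C@@H](O[Si](C)(C)C(C)(C)C)C[C@@]1(C)O[C@@H]21 | intermediate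
31 | angelic acid, (Z)-2-methylbut-2-enoic acid | C/C=C(/C)C(=O)O | starting material
32 | caesium salt of the 8-O-sulfate of 33 | C=C1C(=O)O[C@H]2[C@H]1[C@@H](OS(=O)(=O)[O-])[C@H](OC(=O)/C(C)=C\C)/C(C(=O)OC)=C\[C@@H](O[Si](C)(C)C(C)(C)C)C[C@@]1(C)O[C@@H]21.[Cs+] | intermediate (not isolated)
33 | methyl (2S,4R,5S,6S,7R,8R,9R)-9-angeloyloxy-2-(TBSO)-4,5-epoxy-8-hydroxygermacra-1(10),11(13)-dien-12,6-olid-14-oate | C=C1C(=O)O[C@H]2[C@H]1[C@@H](O)[C@H](OC(=O)/C(C)=C\C)/C(C(=O)OC)=C\[C@@H](O[Si](C)(C)C(C)(C)C)C[C@@]1(C)O[C@@H]21 | intermediate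
34 | 8-O-triflate of 33 | C=C1C(=O)O[C@H]2[C@H]1[C@@H](OS(=O)(=O)C(F)(F)F)[C@H](OC(=O)/C(C)=C\C)/C(C(=O)OC)=C\[C@@H](O[Si](C)(C)C(C)(C)C)C[C@@]1(C)O[C@@H]21 | intermediate (not isolated)
35 | 2-[(Z)-but-2-en-2-yl]-1,3-dioxolan-2-ylium triflate cis-fused at O8 and O9 (C8 inverted, both oxygens cis to C7–C11) | C=C1C(=O)O[C@H]2[C@H]1[C@H](O3)[C@H](O[C+]3/C(C)=C\C)/C(C(=O)OC)=C\[C@@H](O[Si](C)(C)C(C)(C)C)C[C@@]1(C)O[C@@H]21.[O-]S(=O)(=O)C(F)(F)F | intermediate (not isolated)
36 | methyl (2S,4R,5S,6S,7R,8S,9S)-9-acetoxy-8-angeloyloxy-2-(TBSO)-4,5-epoxygermacra-1(10),11(13)-dien-12,6-olid-14-oate | C=C1C(=O)O[C@H]2[C@H]1[C@H](OC(=O)/C(C)=C\C)[C@@H](OC(C)=O)/C(C(=O)OC)=C\[C@@H](O[Si](C)(C)C(C)(C)C)C[C@@]1(C)O[C@@H]21 | intermediate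
37 | methyl (2S,4R,5S,6S,7R,8S,9S)-9-acetoxy-8-angeloyloxy-4,5-epoxy-2-hydroxygermacra-1(10),11(13)-dien-12,6-olid-14-oate (CNP0278274.1) | C=C1C(=O)O[C@H]2[C@H]1[C@H](OC(=O)/C(C)=C\C)[C@@H](OC(C)=O)/C(C(=O)OC)=C\[C@@H](O)C[C@@]1(C)O[C@@H]21 | target

**Count and risks**

Total: 22 steps. Longest linear sequence: 21 steps (1–13 and 15–22; step 14 is a one-step side branch that makes ylide 23).

Steps most likely to fail:

1. Step 17. Intermolecular metathesis (dimers, oligomers) may outrun closure of the ten-membered ring, or the catalyst may rest as a stabilised carbene on the dienoate and migrate double bonds.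
Fallback, from bromo enoate 24 and back at 27: 24 is coupled under the Stille conditions of step 16 with tributyl[(1E)-hepta-1,6-dien-1-yl]stannane F1, prepared by hydrostannation of hept-1-en-6-yne with Bu3SnH. This gives the relay tetraene F2. The catalyst should then load on the unhindered terminal olefin of the tether, expel cyclopentene and arrive as the C9 alkylidene, which closes onto the C7 vinyl group to give 27.

2. Step 18. Osmylation may take the other face of the ring olefin, or both faces, and may touch the methylene lactone.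
Fallback, from 27 and back at 36: if the osmate ester forms cis to the C7–C11 bond, the product is the (8S,9R)-diol F3, in which C8 is already correct. F3 is converted with SOCl2/Et3N into the cyclic sulfite F4 and oxidised (RuCl3 cat., NaIO4) to the cyclic sulfate F5. Caesium acetate in DMF opens F5 at allylic C9 with inversion to the caesium sulfate monoester F6, and H2SO4 (cat.)/H2O/THF frees the hydroxy acetate F7. O8 is then acylated with the mixed anhydride F8, made from angelic acid 31 and 2,4,6-trichlorobenzoyl chloride (Et3N, then F7, toluene, 80 °C), which gives 36. A mixture of 28 and F3 would be separated and each carried on by its own sequence, since both end at 36.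

3. Step 21. After triflation, elimination or participation of the lactone carbonyl may compete with the 9-ester. Acetate may open the dioxolanylium ion at C8 or stop at an orthoester. The angeloyl double bond may isomerise in the cation.
Fallback, from diol 28 and back at 36: the allylic, less hindered hydroxyl at C9 is acetylated (AcCl, 2,4,6-collidine, CH2Cl2, −78 °C) to the 9-acetate F9. O8 is triflated (Tf2O, pyridine) to the triflate F10, which is displaced directly by caesium angelate (from 31 and Cs2CO3; 18-crown-6, toluene) in an SN2 reaction with inversion at C8 to give 36.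

**Further compounds**

F1 | step 17 | tributyl[(1E)-hepta-1,6-dien-1-yl]stannane | CCCC[Sn](CCCC)(CCCC)/C=C/CCCC=C
F2 | step 17 | methyl (2E,4S)-4-(TBSO)-2-[(1E)-hepta-1,6-dien-1-yl]-5-[(2R,3S)-2-methyl-3-{(2S,3S)-4-methylene-5-oxo-3-vinyltetrahydrofuran-2-yl}oxiran-2-yl]pent-2-enoate | C=C[C@H]1C(=C)C(=O)O[C@@H]1[C@@H]1O[C@]1(C)C[C@H](O[Si](C)(C)C(C)(C)C)/C=C(\C=C\CCCC=C)C(=O)OC
F3 | step 18 | methyl (2S,4R,5S,6S,7R,8S,9R)-2-(TBSO)-4,5-epoxy-8,9-dihydroxygermacra-1(10),11(13)-dien-12,6-olid-14-oate | C=C1C(=O)O[C@H]2[C@H]1[C@H](O)[C@H](O)/C(C(=O)OC)=C\[C@@H](O[Si](C)(C)C(C)(C)C)C[C@@]1(C)O[C@@H]21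
F4 | step 18 | 8,9-cyclic sulfite of F3 | C=C1C(=O)O[C@H]2[C@H]1[C@H](O3)[C@H](OS3=O)/C(C(=O)OC)=C\[C@@H](O[Si](C)(C)C(C)(C)C)C[C@@]1(C)O[C@@H]21
F5 | step 18 | 8,9-cyclic sulfate of F3 | C=C1C(=O)O[C@H]2[C@H]1[C@H](O3)[C@H](OS3(=O)=O)/C(C(=O)OC)=C\[C@@H](O[Si](C)(C)C(C)(C)C)C[C@@]1(C)O[C@@H]21
F6 | step 18 | caesium salt of the 8-O-sulfate of F7 | C=C1C(=O)O[C@H]2[C@H]1[C@H](OS(=O)(=O)[O-])[C@@H](OC(C)=O)/C(C(=O)OC)=C\[C@@H](O[Si](C)(C)C(C)(C)C)C[C@@]1(C)O[C@@H]21.[Cs+]
F7 | step 18 | methyl (2S,4R,5S,6S,7R,8S,9S)-9-acetoxy-2-(TBSO)-4,5-epoxy-8-hydroxygermacra-1(10),11(13)-dien-12,6-olid-14-oate | C=C1C(=O)O[C@H]2[C@H]1[C@H](O)[C@@H](OC(C)=O)/C(C(=O)OC)=C\[C@@H](O[Si](C)(C)C(C)(C)C)C[C@@]1(C)O[C@@H]21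
F8 | step 18 | angelic 2,4,6-trichlorobenzoic anhydride | C/C=C(/C)C(=O)OC(=O)c1c(Cl)cc(Cl)cc1Cl
F9 | step 21 | methyl (2S,4R,5S,6S,7R,8R,9S)-9-acetoxy-2-(TBSO)-4,5-epoxy-8-hydroxygermacra-1(10),11(13)-dien-12,6-olid-14-oate | C=C1C(=O)O[C@H]2[C@H]1[C@@H](O)[C@@H](OC(C)=O)/C(C(=O)OC)=C\[C@@H](O[Si](C)(C)C(C)(C)C)C[C@@]1(C)O[C@@H]21
F10 | step 21 | 8-O-triflate of F9 | C=C1C(=O)O[C@H]2[C@H]1[C@@H](OS(=O)(=O)C(F)(F)F)[C@@H](OC(C)=O)/C(C(=O)OC)=C\[C@@H](O[Si](C)(C)C(C)(C)C)C[C@@]1(C)O[C@@H]21
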